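## Retrosynthetic overview
1. Cut C12–C13 (Heck): 9-vinyl clerodane core plus bought 4-bromobutenolide. The vinyl group comes from a CH2CH2Br arm by loss of HBr.
2. The clerodane core comes from an enantio-labdane-type 8β,9β-epoxide by epoxide-triggered backbone shifts (CH3-20 C10→C9, H-5→C10, CH3-19 C4→C5, then loss of H-3). The epoxide oxygen ends as 8β-OH.
3. The epoxy diester comes from a Δ7 bicycle. C6–O is set by allylic oxidation and β-face hydride; C7–O and the epoxide come from a singlet-oxygen ene reaction with Ti oxygen transfer.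
4. The Δ7 bicycle comes from acyclic (3E,7E)-homofarnesyl bromide by one proton-initiated, catalyst-controlled chair–chair cation–olefin bicyclisation.
5. Ring order: ring A, then ring B, both in the same step. The butenolide ring is bought, not formed.

Assumption: (3E,7E)-homofarnesol (bulk feedstock of ambroxide manufacture) and 4-bromofuran-2(5H)-one count as commercial; atom numbers are labdane/clerodane numbers and α/β describe the real molecule drawn with ring A left and C10 top centre (target: 10β-H; CH3-17, -19, -20 all α; 6α-OAc, 7β-isobutyrate, 8β-OH; C11 β).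

## Route

Step 1
Reactants: 1 (3E,7E)-homofarnesol
Product: 2 (3E,7E)-homofarnesyl bromide
Conditions: CBr4, PPh3, CH2Cl2, 0 °C
Reagents that add atoms: carbon tetrabromide BrC(Br)(Br)Br
Why: Appel reaction, an SN2 displacement at the primary carbinol under neutral conditions, so the two internal trisubstituted alkenes keep their E geometry and no stereocentre is involved.

Step 2
Reactants: 2 (3E,7E)-homofarnesyl bromide
Product: 3 Δ7 bicyclic bromide (5β-H 9β-H 10α-CH3)
Conditions: N,N'-bis(trifluoromethylsulfonyl) imidodiphosphorimidate Brønsted acid built from two 3,3'-bis[3,5-bis(trifluoromethyl)phenyl]-BINOL units (antipode giving the 4aR,8aR series, 5 mol %), (CF3)3COH/CH2Cl2, −20 °C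
Reagents that add atoms: none
Why: Proposed new method: the confined strong chiral acid protonates the terminal alkene at C3 inside its pocket, the (E,E)-triene folds chair–chair so that anti-parallel additions (Stork–Eschenmoser rule) close ring A and then ring B and fix 5β-H, 10α-CH3 and 9β-H relative to one another while the catalyst antipode fixes the absolute sense, and the tertiary C8 cation, paired with a non-nucleophilic anion in a non-nucleophilic fluoroalcohol, ends by loss of the axial 7β-H (the drimenol-type Δ7 outcome of low-temperature Brønsted-acid cyclisation of farnesyl substrates); the closest known reaction type is the imidodiphosphorimidate-catalysed asymmetric polyene cyclisation of homofarnesol to ambroxide, from which this differs only in ending by deprotonation instead of O-capture.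

Step 3
Reactants: 3 Δ7 bicyclic bromide
Product: 4 7-en-6-one
Conditions: CrO3, 3,5-dimethylpyrazole, CH2Cl2, −20 °C
Reagents that add atoms: chromium trioxide O=[Cr](=O)=O
Why: CrO3·3,5-dimethylpyrazole allylic oxidation converts the only allylic methylene (C6) into the enone, as known for drimenyl esters, because the other ring allylic position (C9–H) is tertiary and cannot give a ketone, and the primary bromide and the trans ring fusion are untouched.

Step 4
Reactants: 4 7-en-6-one
Product: 6 6α-acetoxy Δ7 bicyclic bromide, via diisobutylaluminium 6α-alkoxide 5 (not isolated)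
Conditions: i-Bu2AlH, CH2Cl2, −78 °C; then Ac2O, DMAP, pyridine, −78 °C to rt
Reagents that add atoms: acetic anhydride CC(=O)OC(C)=O
Why: 1,2-reduction of the enone followed by DMAP-catalysed acetylation in the same flask, in which the α face of C6 is blocked by the syn-axial 10α- and 4α-methyl groups, so hydride adds from the β face and sets the axial 6α-oxygen.

Step 5
Reactants: 6 6α-acetoxy Δ7 bicyclic bromide
Product: 8 7β-hydroxy-8β,9β-epoxide 6α-acetate, via 7β-hydroperoxide 7 (not isolated)
Conditions: O2, visible light, 5,10,15,20-tetraphenylporphyrin (0.5 mol %), Ti(Oi-Pr)4 (10 mol %), 4 Å sieves, CH2Cl2, 0 °C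
Reagents that add atoms: dioxygen O=O
Why: Schenck ene reaction followed by Ti-catalysed hydroxy-directed oxygen transfer, in which singlet oxygen attacks the open β face (the α face carries 10α-CH3 and the axial 6α-OAc), bonds to C7 and removes the axial 9β-H to give the 7β-hydroperoxide with a Δ8(9) alkene, and the peroxide oxygen is then delivered syn to the 7β-oxygen, which sets C7 and C8 and places the C9–O bond on the β face.

Step 6
Reactants: 8 7β-hydroxy-8β,9β-epoxide 6α-acetate
Product: 9 8β,9β-epoxide 6α-acetate 7β-isobutyrate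
Conditions: (i-PrCO)2O, DMAP, Et3N, CH2Cl2, rt
Reagents that add atoms: isobutyric anhydride CC(C)C(=O)OC(=O)C(C)C
Why: DMAP-catalysed (Steglich-type) acylation of the only free hydroxyl, with no acyl migration (O6 and O7 are trans-diaxial) and no Payne rearrangement (O7 and the epoxide are cis).

Step 7
Reactants: 9 8β,9β-epoxide 6α-acetate 7β-isobutyrate
Product: 10 clerodane bromide (Δ3 8β-OH 6α-OAc 7β-isobutyrate)
Conditions: BF3·OEt2 (0.3 equiv), CH2Cl2, −78 to −30 °C; aq NaHCO3
Reagents that add atoms: none
Why: Proposed new method: BF3 binds the epoxide oxygen and the pseudo-axial C9–O bond (C8–O cleavage is disfavoured by the neighbouring 7-acyloxy group) ionises with help from the only anti-periplanar σ-bond, C10–CH3, after which the all-trans-diaxial array 10α-CH3/5β-H/4α-CH3 relays the charge by suprafacial 1,2-shifts (CH3-20 to C9α, H-5 to C10β, CH3-19 to C5α) to C4, the tertiary site farthest from the three electron-withdrawing C–O bonds, where loss of H-3 gives the Δ3 alkene and the proton frees 8β-OH, so C9, C10 and C5 are set stereospecifically by inversion at each migration terminus and C6, C7 and C8 are untouched; the closest known reaction types are the Westphalen rearrangement (methyl shift next to a 6-acetoxy group without acetoxonium capture) and BF3-induced epoxide-opening/methyl–hydride-shift domino sequences of friedo-drimane chemistry, and the shifts copy the labdadienyl-to-kolavenyl cation sequence of clerodane biosynthesis.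

Step 8
Reactants: 10 clerodane bromide; 11 4-bromofuran-2(5H)-one
Product: 13 target CNP0207114.1, via 9-vinyl clerodane 12 (not isolated)
Conditions: Pd(P(t-Bu)2Me)2 (5 mol %), Cy2NMe (3 equiv), dioxane, rt; then 11 (1.5 equiv), 70 °C
Reagents that add atoms: 4-bromofuran-2(5H)-one (11) O=C1C=C(Br)CO1
Why: Pd-catalysed dehydrohalogenation followed by a Mizoroki–Heck reaction with the same catalyst and base, in which zerovalent palladium inserts into the primary C–Br bond and β-hydride elimination gives the terminal vinyl group, the butenolide then adds to the terminal C12, and the only β-hydrogen (on C12, since C9 is quaternary) is lost syn to give the E-diene without touching any stereocentre.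

## Compound list
1 | (3E,7E)-homofarnesol, (3E,7E)-4,8,12-trimethyltrideca-3,7,11-trien-1-ol | CC(C)=CCC/C(C)=C/CC/C(C)=C/CCO | starting material
2 | (3E,7E)-homofarnesyl bromide, (3E,7E)-1-bromo-4,8,12-trimethyltrideca-3,7,11-triene | CC(C)=CCC/C(C)=C/CC/C(C)=C/CCBr | intermediate
3 | (1R,4aR,8aR)-1-(2-bromoethyl)-2,5,5,8a-tetramethyl-1,4,4a,5,6,7,8,8a-octahydronaphthalene; trans-decalin, Δ7, 5β-H, 9β-H, 10α-CH3, CH2CH2Br α on C9 | BrCC[C@@H]1C(C)=CC[C@@H]2C(C)(C)CCC[C@@]12C | intermediate
4 | 7-en-6-one of 3 (C6 ketone conjugated with Δ7; 5β-H, 9β-H, 10α-CH3) | BrCC[C@@H]1C(C)=CC(=O)[C@@H]2C(C)(C)CCC[C@@]12C | intermediate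
5 | diisobutylaluminium 6α-alkoxide of the Δ7 allylic alcohol (6β-H) | BrCC[C@@H]1C(C)=C[C@H](O[Al](CC(C)C)CC(C)C)[C@@H]2C(C)(C)CCC[C@@]12C | intermediate (not isolated)
6 | 6α-acetoxy (axial) Δ7 bicyclic bromide | BrCC[C@@H]1C(C)=C[C@H](OC(C)=O)[C@@H]2C(C)(C)CCC[C@@]12C | intermediate
7 | 7β-hydroperoxy-6α-acetoxy Δ8(9) bicyclic bromide | BrCCC1=C(C)[C@@H](OO)[C@H](OC(C)=O)[C@@H]2C(C)(C)CCC[C@@]12C | intermediate (not isolated)
8 | 8β,9β-epoxy-7β-hydroxy-6α-acetoxy bicyclic bromide (8α-CH3; CH2CH2Br α on C9) | BrCC[C@]12O[C@@]1(C)[C@@H](O)[C@H](OC(C)=O)[C@@H]3C(C)(C)CCC[C@@]23C | intermediate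
9 | 8β,9β-epoxy-6α-acetoxy-7β-isobutyryloxy bicyclic bromide | BrCC[C@]12O[C@@]1(C)[C@@H](OC(=O)C(C)C)[C@H](OC(C)=O)[C@@H]3C(C)(C)CCC[C@@]23C | intermediate
10 | 12-bromo-13,14,15,16-tetranor-neo-clerod-3-ene-6α,7β,8β-triol 6-acetate 7-isobutyrate (5α-, 8α-, 9α-CH3; 10β-H; CH2CH2Br β on C9) | CC(=O)O[C@H]1[C@H](OC(=O)C(C)C)[C@](C)(O)[C@](C)(CCBr)[C@H]2CCC=C(C)[C@]12C | intermediate
11 | 4-bromofuran-2(5H)-one | O=C1C=C(Br)CO1 | starting material
12 | 9β-vinyl analogue of 10 (13,14,15,16-tetranor-neo-cleroda-3,11-diene triol diester) | CC(=O)O[C@H]1[C@H](OC(=O)C(C)C)[C@](C)(O)[C@](C)(C=C)[C@H]2CCC=C(C)[C@]12C | intermediate (not isolated)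
13 | CNP0207114.1, (11E)-6α-acetoxy-8β-hydroxy-7β-isobutyryloxy-neo-cleroda-3,11,13-trien-15,16-olide | CC(=O)O[C@H]1[C@H](OC(=O)C(C)C)[C@](C)(O)[C@](C)(/C=C/C2=CC(=O)OC2)[C@H]2CCC=C(C)[C@]12C | target

Total step count: 8. Longest linear sequence: 8 (1 to 13).

## Steps most likely to fail

**Step 7 (backbone rearrangement).** Three things can go wrong:
- a Meinwald-type shift of CH3-17 or C7 gives an 8-ketone;
- early proton loss from the C10 cation gives halimane-type alkenes;
- the 6α-acetate captures the C5 cation.

The fallback sets out from 4.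
- The aluminium alkoxide 5 is trapped with Et3SiOTf/2,6-lutidine instead of Ac2O to give the 6α-triethylsilyl ether F1.
- F1 is photooxygenated as in step 5 through the 7β-hydroperoxide F2 to the epoxy alcohol F3, which is isobutyrylated to the epoxy ester F4.
- The BF3 rearrangement then runs next to a non-participating and less electron-withdrawing oxygen substituent and gives the clerodane silyl ether F5.
- HF·pyridine frees the 6α-alcohol F6.
- Ac2O/DMAP acetylates only this secondary equatorial hydroxyl (8β-OH is tertiary), which comes back to the route at 10.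

**Step 2 (asymmetric bicyclisation).** The enantioselectivity without a hydrogen-bonding handle is untested, and the Δ7 alkene may form alongside the Δ8(9) and exocyclic isomers. The fallback sets out from 2 and closes the rings one at a time.
- The stoichiometric Lewis-acid-assisted chiral Brønsted acid (S)-2-(2-fluorobenzyloxy)-2'-hydroxy-1,1'-binaphthyl·SnCl4 (toluene, −78 °C) is used only for the enantio-determining protonation and closure of ring A. This gives the monocyclic (5R)-bromide F7 (ring A closed, Δ1(10), 5β-H).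
- Ring B is then closed in a separate diastereoselective step with ClSO3H in 2-nitropropane at −78 °C. The C5 stereocentre steers the chair closure, and the sequence comes back to the route at 3.

**Step 5 (ene regiochemistry).** Abstraction of a CH3-17 hydrogen would give the exocyclic alkene instead of Δ8(9). The fallback sets out from 6.
- mCPBA epoxidises the open β face to give the 7β,8β-epoxide F8.
- MgBr2·OEt2 opens it at the tertiary C8 with inversion to the 8α-bromo-7β-alcohol F9.
- The axial C–Br bond of F9 is anti-periplanar to 9β-H, so DBU-induced E2 elimination gives the Δ8(9) 7β-allylic alcohol F10.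
- VO(acac)2/t-BuOOH epoxidises F10 syn to the hydroxyl, which comes back to the route at 8.

## Further compounds
F1 | step 7 | 6α-triethylsilyloxy Δ7 bicyclic bromide | BrCC[C@@H]1C(C)=C[C@H](O[Si](CC)(CC)CC)[C@@H]2C(C)(C)CCC[C@@]12C
F2 | step 7 | 7β-hydroperoxy-6α-triethylsilyloxy Δ8(9) bicyclic bromide | BrCCC1=C(C)[C@@H](OO)[C@H](O[Si](CC)(CC)CC)[C@@H]2C(C)(C)CCC[C@@]12C
F3 | step 7 | 8β,9β-epoxy-7β-hydroxy-6α-triethylsilyloxy bicyclic bromide | BrCC[C@]12O[C@@]1(C)[C@@H](O)[C@H](O[Si](CC)(CC)CC)[C@@H]3C(C)(C)CCC[C@@]23C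
F4 | step 7 | 8β,9β-epoxy-7β-isobutyryloxy-6α-triethylsilyloxy bicyclic bromide | BrCC[C@]12O[C@@]1(C)[C@@H](OC(=O)C(C)C)[C@H](O[Si](CC)(CC)CC)[C@@H]3C(C)(C)CCC[C@@]23C
F5 | step 7 | clerodane bromide with 6α-OSiEt3, 7β-isobutyrate, 8β-OH, Δ3 | CC[Si](CC)(CC)O[C@H]1[C@H](OC(=O)C(C)C)[C@](C)(O)[C@](C)(CCBr)[C@H]2CCC=C(C)[C@]12C
F6 | step 7 | clerodane bromide with 6α-OH, 7β-isobutyrate, 8β-OH, Δ3 | O[C@H]1[C@H](OC(=O)C(C)C)[C@](C)(O)[C@](C)(CCBr)[C@H]2CCC=C(C)[C@]12C
F7 | step 2 | (R)-6-[(3E)-6-bromo-3-methylhex-3-enyl]-1,5,5-trimethylcyclohexene | BrCC/C=C(C)/CC[C@H]1C(C)=CCCC1(C)C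
F8 | step 5 | 7β,8β-epoxy-6α-acetoxy bicyclic bromide (9β-H, 8α-CH3) | BrCC[C@@H]1[C@@]2(C)O[C@H]2[C@H](OC(C)=O)[C@@H]3C(C)(C)CCC[C@@]13C
F9 | step 5 | 8α-bromo-7β-hydroxy-6α-acetoxy bicyclic bromide (8β-CH3, 9β-H) | BrCC[C@@H]1[C@](C)(Br)[C@@H](O)[C@H](OC(C)=O)[C@@H]2C(C)(C)CCC[C@@]12C
F10 | step 5 | 7β-hydroxy-6α-acetoxy Δ8(9) bicyclic bromide | BrCCC1=C(C)[C@@H](O)[C@H](OC(C)=O)[C@@H]2C(C)(C)CCC[C@@]12C
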